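(The data were computed on assumed constants; scatter was added.)

Time was the awkward variable in these flasks: the earlier runs stopped at 4.00 min and the asked time was 8.0 min, so I took up a comparison of two amounts at one moment, the three-to-two ratio, the amount of complex with three exchanged over the amount of complex with two exchanged. It sets the two sides of the last exchange beside each other, and I did not take it for a constant of the flask.

common to all: starting complex 0.19 M
- cedar: incoming ligand 0.080 M; run made earlier
- ash: incoming ligand 0.14 M; run made earlier
- eta: incoming ligand 0.0950 M; time 8.0 min
- zeta: incoming ligand 0.190 M; time 8.0 min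
- gamma: incoming ligand 0.228 M; time 8.0 min

| run | time / min | complex with three exchanged / % | complex with two exchanged / % | starting complex / % |
|---|---|---|---|---|
| cedar | 0.333 | 0 | 0 | 91.9 |
| cedar | 0.667 | 0 | 1.7 | 87.2 |
| cedar | 1.00 | 0 | 1.9 | 80.6 |
| cedar | 2.00 | 1.2 | 3.3 | 71.1 |
| cedar | 4.00 | 0.9 | 4.7 | 60.2 |
| ash | 0.833 | 1.3 | 3.0 | 73.3 |
| ash | 1.50 | 1.2 | 4.8 | 63.3 |
| ash | 2.50 | 3.0 | 8.1 | 54.1 |
| ash | 3.00 | 3.5 | 7.6 | 50.9 |
| ash | 4.00 | 4.9 | 9.5 | 44.7 |

(readings scatter by 0.5 percentage points)

1. final complex with three exchanged, as a percentage of the starting complex charged, for each flask in turn (eta, zeta, gamma)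

In the ash run at 4.00 min I read a ratio of 0.516, a reading that carries the scatter of 0.5 percentage points in each amount. At 2.50 min the same run had read 0.370, so the readings were still climbing, and I used the later one as a rough figure. Flask zeta was charged with 1.00 of incoming ligand per starting complex, against 0.737 in ash. I took two extreme versions of zeta. In the first, the charged ligand sits entirely in the two upper complexes at this ratio, and counting two and three ligands per complex gives a fraction of 14.5% with three exchanged. In the second, the flask stays where ash stood, and the amount merely scales with the ligand charged, giving 6.65%, less than the first. I expected zeta to lie between: it had twice the time of that reading, yet ash still held 44.7% of starting complex at that reading, so lower forms were still in play. I committed to the middle, 10.6%.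

The forecast gave 1.5%, 8% and 12%, on the ground that “By 8 min, the outcome should therefore be set by ligand equivalents”. For zeta its figure lay inside my window, lower than my middle.

The flasks gave 3.34%, 9.89% and 12.3%, so the forecast held.

    complex with two exchanged + incoming ligand ⇌ leaving ligand + complex with three exchanged (K = 0.630, k = 0.111 M⁻¹ s⁻¹)
    starting complex + incoming ligand ⇌ leaving ligand + complex with one exchanged (K = 0.380, k = 0.0531 M⁻¹ s⁻¹)
    complex with one exchanged + incoming ligand ⇌ leaving ligand + complex with two exchanged (K = 3.17, k = 0.0529 M⁻¹ s⁻¹)
    leaving ligand + starting complex → side product (k = 0.0367 M⁻¹ s⁻¹)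

At the end, flask zeta stood at a ratio of 0.613 and flask gamma at 0.680, both higher than the ash reading of 0.516. Zeta stayed under my first extreme because the last exchange runs back and the time allowed is short, the two acting together. Without that backward run, zeta holds 20.9% of complex with three exchanged; with it, at ten times the time, zeta holds 17.7%.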